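The 16-membered macrolide is cut at C13–C14 (terpenoid numbering from the benzylic carbon C1), between the secondary carbinol carbon and its CH2 neighbour. The hindered tertiary C15 benzoate is made intermolecularly at the outset and the ring is closed by C–C bond formation. The precursor is a seco alkynal carrying ring A, both bromides and the ester. Its terminal alkyne (C12≡C13) on the tertiary carbinol C11 is hydroborated, transmetalated to zinc and added to the non-enolizable C14 aldehyde under amino-alcohol catalysis: one operation closes the macrocycle and sets C14. This exploits the C11(O)–C12–C13–C14(OH)–C15(O-acyl) segment of the macrolide ring. Ring A comes from an enantiospecific, carbonate-terminated bromonium cyclization.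

Key step: step 21

Remark on numbering: the terpenoid carbons are numbered C1 (benzylic CH2, the CH2O carbon of farnesol) to C15 (CMe2–O), and the farnesol-derived carbons keep these numbers throughout. Ring A is the cyclohexene C2–C7 (C2=C3, C6 = CHBr, C7 quaternary); C10 = CHBr, C11 = tertiary carbinol, C14 = secondary carbinol.
Remark on the key step: (−)-3-exo-(dimethylamino)isoborneol is assumed to deliver the alkenyl group to the Si face of the seco aldehyde, as it does with simple aldehydes; if the sense were reversed, the (+)-ligand would be used.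
Remark on materials: the three starting materials and all named reagents are taken to be commercial.

**Route**

Step 1
Reactants: 1 (2E,6E)-farnesol
Product: 2 tert-butyl (2E,6E)-3,7,11-trimethyldodeca-2,6,10-trien-1-yl carbonate
Conditions: n-BuLi (1.05 equiv), THF, −78 °C; then Boc2O (1.2 equiv), −78 °C to rt; H2O
Reagents that add atoms: di-tert-butyl dicarbonate (CC(C)(C)OC(=O)OC(=O)OC(C)(C)C)
Why: O-Acylation of the lithium alkoxide gives the allylic tert-butyl carbonate, which deactivates the C2=C3 alkene towards the later oxidants and serves as the terminating nucleophile of the ring A cyclization; no stereocenter is involved.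

Step 2
Reactants: 2 tert-butyl (2E,6E)-3,7,11-trimethyldodeca-2,6,10-trien-1-yl carbonate
Product: 3 tert-butyl (2E,6E,10E)-12-hydroxy-3,7,11-trimethyldodeca-2,6,10-trien-1-yl carbonate
Conditions: SeO2 (0.3 equiv), t-BuOOH, salicylic acid (cat.), CH2Cl2, rt
Reagents that add atoms: selenium dioxide (O=[Se]=O); tert-butyl hydroperoxide (CC(C)(C)OO)
Why: Allylic oxidation (ene reaction, then [2,3]-sigmatropic shift of the allylseleninic acid) is selective for the (E)-methyl group of the terminal isopropylidene unit of farnesyl esters and carbonates; no stereocenter is formed and the (10E) geometry is kept.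

Step 3
Reactants: 3 tert-butyl (2E,6E,10E)-12-hydroxy-3,7,11-trimethyldodeca-2,6,10-trien-1-yl carbonate
Product: 4 tert-butyl (2E,6E,10E)-3,7,11-trimethyl-12-(pivaloyloxy)dodeca-2,6,10-trien-1-yl carbonate
Conditions: t-BuCOCl, pyridine, 4-(dimethylamino)pyridine (cat.), CH2Cl2, 0 °C to rt
Reagents that add atoms: pivaloyl chloride (CC(C)(C)C(Cl)=O)
Why: Acylation of the primary allylic alcohol gives an ester that survives the later carbonate methanolysis and, like the C1 carbonate, deactivates its neighbouring trisubstituted alkene towards electrophilic oxidants.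

Step 4
Reactants: 4 tert-butyl (2E,6E,10E)-3,7,11-trimethyl-12-(pivaloyloxy)dodeca-2,6,10-trien-1-yl carbonate
Product: 5 tert-butyl (2E,10E)-(6R,7R)-6,7-epoxy-3,7,11-trimethyl-12-(pivaloyloxy)dodeca-2,10-dien-1-yl carbonate
Conditions: D-fructose-derived Shi ketone (1,2:4,5-di-O-isopropylidene-β-D-erythro-2,3-hexodiulo-2,6-pyranose, 0.3 equiv), KHSO5 (Oxone), K2CO3, Bu4NHSO4 (cat.), MeCN/CH2(OMe)2/aq. Na2B4O7 buffer, 0 °C
Reagents that add atoms: potassium peroxymonosulfate, KHSO5 ([K+].[O-]S(=O)(=O)OO)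
Why: Shi asymmetric epoxidation should occur at C6=C7, the only trisubstituted alkene without an allylic acyloxy group, and the D-fructose-derived ketone sets both centres as (6R,7R) through the spiro transition state.

Step 5
Reactants: 5 tert-butyl (2E,10E)-(6R,7R)-6,7-epoxy-3,7,11-trimethyl-12-(pivaloyloxy)dodeca-2,10-dien-1-yl carbonate
Product: 6 tert-butyl (2E,10E)-(6S,7R)-6-bromo-7-hydroxy-3,7,11-trimethyl-12-(pivaloyloxy)dodeca-2,10-dien-1-yl carbonate
Conditions: Li2NiBr4, THF, 0 °C to rt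
Reagents that add atoms: dilithium tetrabromonickelate, Li2NiBr4 ([Li+].[Li+].[Ni+2].[Br-].[Br-].[Br-].[Br-])
Why: SN2 opening of the trisubstituted epoxide by bromide at the less substituted carbon C6 proceeds with inversion to the (6S)-bromide and leaves the C7–O bond, hence (7R), untouched.

Step 6
Reactants: 6 tert-butyl (2E,10E)-(6S,7R)-6-bromo-7-hydroxy-3,7,11-trimethyl-12-(pivaloyloxy)dodeca-2,10-dien-1-yl carbonate
Product: 7 (4aR,5S,6S,8aS)-6-bromo-5,8a-dimethyl-5-[(3E)-4-methyl-5-(pivaloyloxy)pent-3-en-1-yl]hexahydro-4H-1,3-benzodioxin-2-one (trans-fused cyclic carbonate)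
Conditions: BF3·OEt2 (1.5 equiv), MeNO2, −30 °C, 0.01 M; aq. NaHCO3
Reagents that add atoms: none
Why: Enantiospecific bromonium-ion cation–olefin cyclization terminated by the tert-butyl carbonate: ionization of the tertiary alcohol with anchimeric assistance by the vicinal bromine gives the bridged bromonium ion, which the C2=C3 alkene opens at C7 anti to bromine through a chair transition state (C6 stays S, C7 is formed S with net retention), and the C3 cation is captured anti by the carbonate carbonyl oxygen with loss of isobutene, so that one trans-fused cyclic carbonate results and no regioisomeric alkenes arise from proton loss; the auxiliary centres C2 (R) and C3 (S) follow from the (2E) geometry and are removed in step 8.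

Step 7
Reactants: 7 (4aR,5S,6S,8aS)-6-bromo-5,8a-dimethyl-5-[(3E)-4-methyl-5-(pivaloyloxy)pent-3-en-1-yl]hexahydro-4H-1,3-benzodioxin-2-one
Product: 8 (1S,2R,3S,4S)-4-bromo-2-(hydroxymethyl)-1,3-dimethyl-3-[(3E)-4-methyl-5-(pivaloyloxy)pent-3-en-1-yl]cyclohexan-1-ol
Conditions: K2CO3 (0.3 equiv), MeOH, 0 °C to rt
Reagents that add atoms: none
Why: Base-catalysed transesterification opens the six-membered cyclic carbonate (released as dimethyl carbonate) much faster than it attacks the hindered pivalate, and the equatorial neopentyl-type bromide is inert to these conditions.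

Step 8
Reactants: 8 (1S,2R,3S,4S)-4-bromo-2-(hydroxymethyl)-1,3-dimethyl-3-[(3E)-4-methyl-5-(pivaloyloxy)pent-3-en-1-yl]cyclohexan-1-ol
Product: 11 (5S,6S)-5-bromo-2,6-dimethyl-6-[(3E)-4-methyl-5-(pivaloyloxy)pent-3-en-1-yl]cyclohex-1-ene-1-carbaldehyde, via β-hydroxy aldehyde 9 (not isolated), via tertiary mesylate 10 (not isolated)
Conditions: Dess–Martin periodinane, NaHCO3, CH2Cl2, 0 °C to rt; filtration, crude used directly; then MsCl (2 equiv), Et3N (5 equiv), CH2Cl2, 0 °C to rt; DBU (0.2 equiv), rt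
Reagents that add atoms: none
Why: Dess–Martin oxidation converts only the primary hydroxyl group into the aldehyde, sulfene-type mesylation activates the tertiary β-hydroxyl group, and E1cB elimination through the aldehyde enolate (completed by DBU, which also moves any β,γ-isomer into conjugation as in the α- to β-cyclocitral isomerization) gives the tetrasubstituted enal, so that the auxiliary centres C2 and C3 disappear.

Step 9
Reactants: 12 methyl 2-hydroxy-2-methylpropanoate
Product: 13 2-hydroxy-N-methoxy-N,2-dimethylpropanamide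
Conditions: MeONHMe·HCl (1.5 equiv), iPrMgCl (4.5 equiv), THF, −20 to 0 °C
Reagents that add atoms: N,O-dimethylhydroxylamine hydrochloride (CNOC.Cl)
Why: Weinreb amide synthesis by aminolysis of the ester with the magnesium amide; the amide is the latent C14 aldehyde and no stereocenter is involved.

Step 10
Reactants: 13 2-hydroxy-N-methoxy-N,2-dimethylpropanamide; 14 4-(benzyloxy)benzoyl chloride
Product: 15 1-[methoxy(methyl)amino]-2-methyl-1-oxopropan-2-yl 4-(benzyloxy)benzoate
Conditions: LiN(SiMe3)2, THF, −78 °C; then 14, −78 °C to rt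
Reagents that add atoms: none
Why: O-Acylation of the lithium alkoxide of the tertiary alcohol by the acid chloride forms the hindered tertiary benzoate (the future C15–O ester) intermolecularly, where an excess of either partner can be used.

Step 11
Reactants: 15 1-[methoxy(methyl)amino]-2-methyl-1-oxopropan-2-yl 4-(benzyloxy)benzoate
Product: 16 1-[methoxy(methyl)amino]-2-methyl-1-oxopropan-2-yl 4-(benzyloxy)-3-iodobenzoate
Conditions: N-iodosuccinimide, CF3CO2H (cat.), MeCN, rt
Reagents that add atoms: N-iodosuccinimide (O=C1CCC(=O)N1I)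
Why: Electrophilic aromatic iodination takes place ortho to the benzyloxy group, the position activated by the ether and meta to the ester.

Step 12
Reactants: 16 1-[methoxy(methyl)amino]-2-methyl-1-oxopropan-2-yl 4-(benzyloxy)-3-iodobenzoate; 11 (5S,6S)-5-bromo-2,6-dimethyl-6-[(3E)-4-methyl-5-(pivaloyloxy)pent-3-en-1-yl]cyclohex-1-ene-1-carbaldehyde
Product: 18 1-[methoxy(methyl)amino]-2-methyl-1-oxopropan-2-yl 4-(benzyloxy)-3-{[(5S,6S)-5-bromo-2,6-dimethyl-6-[(3E)-4-methyl-5-(pivaloyloxy)pent-3-en-1-yl]cyclohex-1-en-1-yl](hydroxy)methyl}benzoate (carbinol epimers), via arylmagnesium chloride 17 (not isolated)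
Conditions: iPrMgCl·LiCl (1.05 equiv), THF, −40 °C; then 11, −40 to −10 °C; aq. NH4Cl
Reagents that add atoms: none
Why: Iodine–magnesium exchange gives a functionalized arylmagnesium reagent that tolerates the hindered ester and amide at low temperature and adds 1,2 to the β,β-disubstituted enal; the new carbinol centre C1 is formed without control and is removed in step 13.

Step 13
Reactants: 18 1-[methoxy(methyl)amino]-2-methyl-1-oxopropan-2-yl 4-(benzyloxy)-3-{[(5S,6S)-5-bromo-2,6-dimethyl-6-[(3E)-4-methyl-5-(pivaloyloxy)pent-3-en-1-yl]cyclohex-1-en-1-yl](hydroxy)methyl}benzoate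
Product: 19 1-[methoxy(methyl)amino]-2-methyl-1-oxopropan-2-yl 4-(benzyloxy)-3-{[(5S,6S)-5-bromo-2,6-dimethyl-6-[(3E)-4-methyl-5-(pivaloyloxy)pent-3-en-1-yl]cyclohex-1-en-1-yl]methyl}benzoate
Conditions: Et3SiH (5 equiv), BF3·OEt2 (2 equiv), CH2Cl2, −78 °C
Reagents that add atoms: none
Why: Ionic hydrogenation: the benzylic and allylic alcohol ionizes and the silane should deliver hydride to the benzylic terminus C1, the less hindered end of the cation, which keeps the tetrasubstituted C2=C3 alkene.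

Step 14
Reactants: 19 1-[methoxy(methyl)amino]-2-methyl-1-oxopropan-2-yl 4-(benzyloxy)-3-{[(5S,6S)-5-bromo-2,6-dimethyl-6-[(3E)-4-methyl-5-(pivaloyloxy)pent-3-en-1-yl]cyclohex-1-en-1-yl]methyl}benzoate
Product: 20 1-[methoxy(methyl)amino]-2-methyl-1-oxopropan-2-yl 4-(benzyloxy)-3-{[(5S,6S)-5-bromo-6-[(3E)-5-hydroxy-4-methylpent-3-en-1-yl]-2,6-dimethylcyclohex-1-en-1-yl]methyl}benzoate
Conditions: NaOMe (0.3 equiv), MeOH, 0 °C to rt
Reagents that add atoms: none
Why: Methanolysis of the primary allylic pivalate; the tertiary-alkyl, electron-rich benzoate is shielded by the quaternary C15 and should react far more slowly.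

Step 15
Reactants: 20 1-[methoxy(methyl)amino]-2-methyl-1-oxopropan-2-yl 4-(benzyloxy)-3-{[(5S,6S)-5-bromo-6-[(3E)-5-hydroxy-4-methylpent-3-en-1-yl]-2,6-dimethylcyclohex-1-en-1-yl]methyl}benzoate
Product: 21 1-[methoxy(methyl)amino]-2-methyl-1-oxopropan-2-yl 4-(benzyloxy)-3-{[(5S,6S)-5-bromo-6-{2-[(2S,3S)-3-(hydroxymethyl)-3-methyloxiran-2-yl]ethyl}-2,6-dimethylcyclohex-1-en-1-yl]methyl}benzoate
Conditions: Ti(OiPr)4 (0.2 equiv), L-(+)-diethyl tartrate (0.24 equiv), t-BuOOH, 4 Å molecular sieves, CH2Cl2, −20 °C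
Reagents that add atoms: tert-butyl hydroperoxide (CC(C)(C)OO)
Why: Sharpless asymmetric epoxidation of the (E)-2-methyl allylic alcohol; L-(+)-tartrate gives the (10S,11S)-epoxy alcohol under reagent control, independent of ring A, and the isolated tetrasubstituted alkene is not touched.

Step 16
Reactants: 21 1-[methoxy(methyl)amino]-2-methyl-1-oxopropan-2-yl 4-(benzyloxy)-3-{[(5S,6S)-5-bromo-6-{2-[(2S,3S)-3-(hydroxymethyl)-3-methyloxiran-2-yl]ethyl}-2,6-dimethylcyclohex-1-en-1-yl]methyl}benzoate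
Product: 22 1-[methoxy(methyl)amino]-2-methyl-1-oxopropan-2-yl 4-(benzyloxy)-3-{[(5S,6S)-5-bromo-6-[(3R,4S)-3-bromo-4,5-dihydroxy-4-methylpentyl]-2,6-dimethylcyclohex-1-en-1-yl]methyl}benzoate
Conditions: Ti(OiPr)4 (1.5 equiv), Et2NH·HBr (2 equiv), CH2Cl2, rt
Reagents that add atoms: diethylammonium bromide (CC[NH2+]CC.[Br-])
Why: Titanium-assisted opening of the 2,3-epoxy alcohol: chelation of the epoxy alkoxide directs bromide to C10 (the carbon remote from the hydroxyl group) in an SN2 step with inversion, which gives the (10R)-bromide and keeps (11S).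

Step 17
Reactants: 22 1-[methoxy(methyl)amino]-2-methyl-1-oxopropan-2-yl 4-(benzyloxy)-3-{[(5S,6S)-5-bromo-6-[(3R,4S)-3-bromo-4,5-dihydroxy-4-methylpentyl]-2,6-dimethylcyclohex-1-en-1-yl]methyl}benzoate
Product: 23 1-[methoxy(methyl)amino]-2-methyl-1-oxopropan-2-yl 4-(benzyloxy)-3-{[(5S,6S)-5-bromo-6-[(3R,4S)-3-bromo-4-methyl-4,5-bis(triethylsilyloxy)pentyl]-2,6-dimethylcyclohex-1-en-1-yl]methyl}benzoate
Conditions: Et3SiOTf (3 equiv), 2,6-lutidine, CH2Cl2, −78 to 0 °C
Reagents that add atoms: triethylsilyl trifluoromethanesulfonate (CC[Si](CC)(CC)OS(=O)(=O)C(F)(F)F)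
Why: The silyl triflate silylates both the primary and the hindered tertiary hydroxyl group; the tertiary silyl ether prevents epoxide re-closure of the bromohydrin under the basic conditions of step 19 and protects C11–OH in the key step.

Step 18
Reactants: 23 1-[methoxy(methyl)amino]-2-methyl-1-oxopropan-2-yl 4-(benzyloxy)-3-{[(5S,6S)-5-bromo-6-[(3R,4S)-3-bromo-4-methyl-4,5-bis(triethylsilyloxy)pentyl]-2,6-dimethylcyclohex-1-en-1-yl]methyl}benzoate
Product: 24 1-[methoxy(methyl)amino]-2-methyl-1-oxopropan-2-yl 4-(benzyloxy)-3-{[(5S,6S)-5-bromo-6-[(3R,4S)-3-bromo-4-methyl-5-oxo-4-(triethylsilyloxy)pentyl]-2,6-dimethylcyclohex-1-en-1-yl]methyl}benzoate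
Conditions: (COCl)2, DMSO, CH2Cl2, −78 to −40 °C; Et3N, to 0 °C
Reagents that add atoms: none
Why: Swern conditions cleave and oxidize a primary triethylsilyl ether directly to the aldehyde while the tertiary silyl ether stays; the α-carbon C11 is quaternary and cannot epimerize.

Step 19
Reactants: 24 1-[methoxy(methyl)amino]-2-methyl-1-oxopropan-2-yl 4-(benzyloxy)-3-{[(5S,6S)-5-bromo-6-[(3R,4S)-3-bromo-4-methyl-5-oxo-4-(triethylsilyloxy)pentyl]-2,6-dimethylcyclohex-1-en-1-yl]methyl}benzoate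
Product: 25 1-[methoxy(methyl)amino]-2-methyl-1-oxopropan-2-yl 4-(benzyloxy)-3-{[(5S,6S)-5-bromo-6-[(3R,4S)-3-bromo-4-methyl-4-(triethylsilyloxy)hex-5-yn-1-yl]-2,6-dimethylcyclohex-1-en-1-yl]methyl}benzoate
Conditions: dimethyl (1-diazo-2-oxopropyl)phosphonate, K2CO3, MeOH, 0 °C to rt
Reagents that add atoms: dimethyl (1-diazo-2-oxopropyl)phosphonate (COP(=O)(OC)C(=[N+]=[N-])C(C)=O)
Why: Ohira–Bestmann (Seyferth–Gilbert) homologation converts the aldehyde into the terminal alkyne C12≡C13 under mild base, which the silylated bromohydrin and the hindered ester tolerate.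

Step 20
Reactants: 25 1-[methoxy(methyl)amino]-2-methyl-1-oxopropan-2-yl 4-(benzyloxy)-3-{[(5S,6S)-5-bromo-6-[(3R,4S)-3-bromo-4-methyl-4-(triethylsilyloxy)hex-5-yn-1-yl]-2,6-dimethylcyclohex-1-en-1-yl]methyl}benzoate
Product: 26 2-methyl-1-oxopropan-2-yl 4-(benzyloxy)-3-{[(5S,6S)-5-bromo-6-[(3R,4S)-3-bromo-4-methyl-4-(triethylsilyloxy)hex-5-yn-1-yl]-2,6-dimethylcyclohex-1-en-1-yl]methyl}benzoate
Conditions: iBu2AlH (1.3 equiv), THF, −78 °C; aq. potassium sodium tartrate
Reagents that add atoms: none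
Why: Reduction of the Weinreb amide stops at the chelated tetrahedral aluminium intermediate and releases the non-enolizable aldehyde on hydrolysis, while the tertiary-alkyl, electron-rich benzoate should be reduced more slowly at −78 °C.

Step 21
Reactants: 26 2-methyl-1-oxopropan-2-yl 4-(benzyloxy)-3-{[(5S,6S)-5-bromo-6-[(3R,4S)-3-bromo-4-methyl-4-(triethylsilyloxy)hex-5-yn-1-yl]-2,6-dimethylcyclohex-1-en-1-yl]methyl}benzoate
Product: 29 (12E)-12,13-didehydro-11-O-(triethylsilyl)bromophycolide G phenol benzyl ether (6S,7S,10R,11S,14S), via alkenylborane 27 (not isolated), via alkenylzinc 28 (not isolated)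
Conditions: Cy2BH (1.1 equiv), hexane/toluene, 0 °C to rt; then slow addition (syringe pump, final 2 mM) to Et2Zn (1.5 equiv), (−)-3-exo-(dimethylamino)isoborneol (10 mol%), toluene, 0 °C; aq. NH4Cl at 0 °C
Reagents that add atoms: none
Why: Syn-hydroboration of the terminal alkyne places boron on C13 and gives the (E)-alkenylborane; boron-to-zinc exchange with Et2Zn gives the alkenyl(ethyl)zinc, which adds to the C14 aldehyde inside the chiral zinc aminoalkoxide complex. The closest known reaction type is the catalytic asymmetric alkenylzinc–aldehyde addition in its macrocyclizing form, which turns ω-alkynals into macrocyclic (E)-allylic alcohols. The 16-membered ring closes by intramolecular 1,2-addition to the aldehyde (exo-trig, carbonyl oxygen outside the ring), and the (E) geometry of C12=C13 follows from the syn-hydroboration. The new stereocenter C14 is set by the ligand, which should direct the alkenyl group to the Si face and give the (14S)-alcohol irrespective of the remote centres. The step needs hydroboration of the alkyne in preference to the aldehyde and to the tetrasubstituted ring alkene, which the bulk of Cy2BH and the quaternary C15 next to the aldehyde should secure, and ring closure over oligomerization, which slow addition, high dilution and the rigid arene and ring A segments favour. The zinc alkoxide is quenched cold so that the benzoate does not migrate from the tertiary oxygen to the new secondary one.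

Step 22
Reactants: 29 (12E)-12,13-didehydro-11-O-(triethylsilyl)bromophycolide G phenol benzyl ether
Product: 31 bromophycolide G, via silyl ether 30 (not isolated)
Conditions: H2 (1 atm), Pd/C (10 wt%), EtOAc, rt; then argon purge, MeOH, aq. HCl (1 M), rt
Reagents that add atoms: none
Why: Catalytic hydrogenation saturates the disubstituted C12=C13 alkene and hydrogenolyses the benzyl ether while the hindered tetrasubstituted ring alkene and the alkyl bromides should remain, and mild acid then cleaves the tertiary triethylsilyl ether; no stereocenter is affected.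

**Compound list**

1 | (2E,6E)-farnesol | OC/C=C(\C)CC/C=C(\C)CCC=C(C)C | starting material
2 | tert-butyl (2E,6E)-3,7,11-trimethyldodeca-2,6,10-trien-1-yl carbonate | CC(C)(C)OC(=O)OC/C=C(\C)CC/C=C(\C)CCC=C(C)C | intermediate
3 | tert-butyl (2E,6E,10E)-12-hydroxy-3,7,11-trimethyldodeca-2,6,10-trien-1-yl carbonate | CC(C)(C)OC(=O)OC/C=C(\C)CC/C=C(\C)CC/C=C(\C)CO | intermediate
4 | tert-butyl (2E,6E,10E)-3,7,11-trimethyl-12-(pivaloyloxy)dodeca-2,6,10-trien-1-yl carbonate | CC(C)(C)OC(=O)OC/C=C(\C)CC/C=C(\C)CC/C=C(\C)COC(=O)C(C)(C)C | intermediate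
5 | tert-butyl (2E,10E)-(6R,7R)-6,7-epoxy-3,7,11-trimethyl-12-(pivaloyloxy)dodeca-2,10-dien-1-yl carbonate | CC(C)(C)OC(=O)OC/C=C(\C)CC[C@H]1O[C@]1(C)CC/C=C(\C)COC(=O)C(C)(C)C | intermediate
6 | tert-butyl (2E,10E)-(6S,7R)-6-bromo-7-hydroxy-3,7,11-trimethyl-12-(pivaloyloxy)dodeca-2,10-dien-1-yl carbonate | CC(C)(C)OC(=O)OC/C=C(\C)CC[C@H](Br)[C@](C)(O)CC/C=C(\C)COC(=O)C(C)(C)C | intermediate
7 | (4aR,5S,6S,8aS)-6-bromo-5,8a-dimethyl-5-[(3E)-4-methyl-5-(pivaloyloxy)pent-3-en-1-yl]hexahydro-4H-1,3-benzodioxin-2-one | O=C1OC[C@@H]2[C@@](C)(O1)CC[C@H](Br)[C@@]2(C)CC/C=C(\C)COC(=O)C(C)(C)C | intermediate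
8 | (1S,2R,3S,4S)-4-bromo-2-(hydroxymethyl)-1,3-dimethyl-3-[(3E)-4-methyl-5-(pivaloyloxy)pent-3-en-1-yl]cyclohexan-1-ol | OC[C@@H]1[C@@](C)(O)CC[C@H](Br)[C@@]1(C)CC/C=C(\C)COC(=O)C(C)(C)C | intermediate
9 | (1S,2S,3S,6S)-3-bromo-6-hydroxy-2,6-dimethyl-2-[(3E)-4-methyl-5-(pivaloyloxy)pent-3-en-1-yl]cyclohexane-1-carbaldehyde | O=C[C@@H]1[C@@](C)(O)CC[C@H](Br)[C@@]1(C)CC/C=C(\C)COC(=O)C(C)(C)C | intermediate (not isolated)
10 | (1S,2S,3S,4S)-4-bromo-2-formyl-1,3-dimethyl-3-[(3E)-4-methyl-5-(pivaloyloxy)pent-3-en-1-yl]cyclohexyl methanesulfonate | O=C[C@@H]1[C@@](C)(OS(C)(=O)=O)CC[C@H](Br)[C@@]1(C)CC/C=C(\C)COC(=O)C(C)(C)C | intermediate (not isolated)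
11 | (5S,6S)-5-bromo-2,6-dimethyl-6-[(3E)-4-methyl-5-(pivaloyloxy)pent-3-en-1-yl]cyclohex-1-ene-1-carbaldehyde | O=CC1=C(C)CC[C@H](Br)[C@@]1(C)CC/C=C(\C)COC(=O)C(C)(C)C | intermediate
12 | methyl 2-hydroxy-2-methylpropanoate | COC(=O)C(C)(C)O | starting material
13 | 2-hydroxy-N-methoxy-N,2-dimethylpropanamide | CON(C)C(=O)C(C)(C)O | intermediate
14 | 4-(benzyloxy)benzoyl chloride | O=C(Cl)c1ccc(OCc2ccccc2)cc1 | starting material
15 | 1-[methoxy(methyl)amino]-2-methyl-1-oxopropan-2-yl 4-(benzyloxy)benzoate | CON(C)C(=O)C(C)(C)OC(=O)c1ccc(OCc2ccccc2)cc1 | intermediate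
16 | 1-[methoxy(methyl)amino]-2-methyl-1-oxopropan-2-yl 4-(benzyloxy)-3-iodobenzoate | CON(C)C(=O)C(C)(C)OC(=O)c1ccc(OCc2ccccc2)c(I)c1 | intermediate
17 | arylmagnesium chloride derived from 16 (Mg in place of I) | CON(C)C(=O)C(C)(C)OC(=O)c1ccc(OCc2ccccc2)c([Mg]Cl)c1 | intermediate (not isolated)
18 | 1-[methoxy(methyl)amino]-2-methyl-1-oxopropan-2-yl 4-(benzyloxy)-3-{[(5S,6S)-5-bromo-2,6-dimethyl-6-[(3E)-4-methyl-5-(pivaloyloxy)pent-3-en-1-yl]cyclohex-1-en-1-yl](hydroxy)methyl}benzoate (carbinol epimers) | CON(C)C(=O)C(C)(C)OC(=O)c1ccc(OCc2ccccc2)c(c1)C(O)C1=C(C)CC[C@H](Br)[C@@]1(C)CC/C=C(\C)COC(=O)C(C)(C)C | intermediate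
19 | 1-[methoxy(methyl)amino]-2-methyl-1-oxopropan-2-yl 4-(benzyloxy)-3-{[(5S,6S)-5-bromo-2,6-dimethyl-6-[(3E)-4-methyl-5-(pivaloyloxy)pent-3-en-1-yl]cyclohex-1-en-1-yl]methyl}benzoate | CON(C)C(=O)C(C)(C)OC(=O)c1ccc(OCc2ccccc2)c(c1)CC1=C(C)CC[C@H](Br)[C@@]1(C)CC/C=C(\C)COC(=O)C(C)(C)C | intermediate
20 | 1-[methoxy(methyl)amino]-2-methyl-1-oxopropan-2-yl 4-(benzyloxy)-3-{[(5S,6S)-5-bromo-6-[(3E)-5-hydroxy-4-methylpent-3-en-1-yl]-2,6-dimethylcyclohex-1-en-1-yl]methyl}benzoate | CON(C)C(=O)C(C)(C)OC(=O)c1ccc(OCc2ccccc2)c(c1)CC1=C(C)CC[C@H](Br)[C@@]1(C)CC/C=C(\C)CO | intermediate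
21 | 1-[methoxy(methyl)amino]-2-methyl-1-oxopropan-2-yl 4-(benzyloxy)-3-{[(5S,6S)-5-bromo-6-{2-[(2S,3S)-3-(hydroxymethyl)-3-methyloxiran-2-yl]ethyl}-2,6-dimethylcyclohex-1-en-1-yl]methyl}benzoate | CON(C)C(=O)C(C)(C)OC(=O)c1ccc(OCc2ccccc2)c(c1)CC1=C(C)CC[C@H](Br)[C@@]1(C)CC[C@@H]2O[C@@]2(C)CO | intermediate
22 | 1-[methoxy(methyl)amino]-2-methyl-1-oxopropan-2-yl 4-(benzyloxy)-3-{[(5S,6S)-5-bromo-6-[(3R,4S)-3-bromo-4,5-dihydroxy-4-methylpentyl]-2,6-dimethylcyclohex-1-en-1-yl]methyl}benzoate | CON(C)C(=O)C(C)(C)OC(=O)c1ccc(OCc2ccccc2)c(c1)CC1=C(C)CC[C@H](Br)[C@@]1(C)CC[C@@H](Br)[C@@](C)(O)CO | intermediate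
23 | 1-[methoxy(methyl)amino]-2-methyl-1-oxopropan-2-yl 4-(benzyloxy)-3-{[(5S,6S)-5-bromo-6-[(3R,4S)-3-bromo-4-methyl-4,5-bis(triethylsilyloxy)pentyl]-2,6-dimethylcyclohex-1-en-1-yl]methyl}benzoate | CON(C)C(=O)C(C)(C)OC(=O)c1ccc(OCc2ccccc2)c(c1)CC1=C(C)CC[C@H](Br)[C@@]1(C)CC[C@@H](Br)[C@@](C)(O[Si](CC)(CC)CC)CO[Si](CC)(CC)CC | intermediate
24 | 1-[methoxy(methyl)amino]-2-methyl-1-oxopropan-2-yl 4-(benzyloxy)-3-{[(5S,6S)-5-bromo-6-[(3R,4S)-3-bromo-4-methyl-5-oxo-4-(triethylsilyloxy)pentyl]-2,6-dimethylcyclohex-1-en-1-yl]methyl}benzoate | CON(C)C(=O)C(C)(C)OC(=O)c1ccc(OCc2ccccc2)c(c1)CC1=C(C)CC[C@H](Br)[C@@]1(C)CC[C@@H](Br)[C@@](C)(O[Si](CC)(CC)CC)C=O | intermediate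
25 | 1-[methoxy(methyl)amino]-2-methyl-1-oxopropan-2-yl 4-(benzyloxy)-3-{[(5S,6S)-5-bromo-6-[(3R,4S)-3-bromo-4-methyl-4-(triethylsilyloxy)hex-5-yn-1-yl]-2,6-dimethylcyclohex-1-en-1-yl]methyl}benzoate | CON(C)C(=O)C(C)(C)OC(=O)c1ccc(OCc2ccccc2)c(c1)CC1=C(C)CC[C@H](Br)[C@@]1(C)CC[C@@H](Br)[C@@](C)(O[Si](CC)(CC)CC)C#C | intermediate
26 | 2-methyl-1-oxopropan-2-yl 4-(benzyloxy)-3-{[(5S,6S)-5-bromo-6-[(3R,4S)-3-bromo-4-methyl-4-(triethylsilyloxy)hex-5-yn-1-yl]-2,6-dimethylcyclohex-1-en-1-yl]methyl}benzoate (seco alkynal) | O=CC(C)(C)OC(=O)c1ccc(OCc2ccccc2)c(c1)CC1=C(C)CC[C@H](Br)[C@@]1(C)CC[C@@H](Br)[C@@](C)(O[Si](CC)(CC)CC)C#C | intermediate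
27 | (E)-alkenyl(dicyclohexyl)borane from 26 (BCy2 on C13) | O=CC(C)(C)OC(=O)c1ccc(OCc2ccccc2)c(c1)CC1=C(C)CC[C@H](Br)[C@@]1(C)CC[C@@H](Br)[C@@](C)(O[Si](CC)(CC)CC)/C=C/B(C1CCCCC1)C1CCCCC1 | intermediate (not isolated)
28 | (E)-alkenyl(ethyl)zinc from 27 (ZnEt on C13) | O=CC(C)(C)OC(=O)c1ccc(OCc2ccccc2)c(c1)CC1=C(C)CC[C@H](Br)[C@@]1(C)CC[C@@H](Br)[C@@](C)(O[Si](CC)(CC)CC)/C=C/[Zn]CC | intermediate (not isolated)
29 | (12E)-12,13-didehydro-11-O-(triethylsilyl)bromophycolide G phenol benzyl ether (6S,7S,10R,11S,14S) | CC1=C2Cc3cc(ccc3OCc4ccccc4)C(=O)OC(C)(C)[C@@H](O)/C=C/[C@](C)(O[Si](CC)(CC)CC)[C@H](Br)CC[C@]2(C)[C@@H](Br)CC1 | intermediate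
30 | 11-O-(triethylsilyl)bromophycolide G | CC1=C2Cc3cc(ccc3O)C(=O)OC(C)(C)[C@@H](O)CC[C@](C)(O[Si](CC)(CC)CC)[C@H](Br)CC[C@]2(C)[C@@H](Br)CC1 | intermediate (not isolated)
31 | bromophycolide G (6S,7S,10R,11S,14S) | CC1=C2Cc3cc(ccc3O)C(=O)OC(C)(C)[C@@H](O)CC[C@](C)(O)[C@H](Br)CC[C@]2(C)[C@@H](Br)CC1 | target

**Step count and risks**

Total step count: 22. Longest linear sequence: 19 steps (steps 1–8 and 12–22); steps 9–11 build the aryl fragment.

Steps most likely to fail:

1. Step 21 (macrocyclization). The hindered alkyne may be hydroborated more slowly than the dialkylborane reduces the aldehyde, ring closure may lose to intermolecular addition, and chelation of zinc by the α-acyloxy group may erode the ligand-controlled facial selectivity. The fallback separates metalation from the aldehyde and changes the bond-forming reaction. It sets out from alkyne 25: palladium-catalysed syn-hydrostannation (Bu3SnH, PdCl2(PPh3)2 cat., THF, 0 °C) would give the (E)-vinylstannane F1 (not isolated), and iododestannylation (I2, CH2Cl2, 0 °C) the (E)-vinyl iodide F2. Reduction of the Weinreb amide as in step 20 would give the iodo aldehyde F3. An intramolecular asymmetric Nozaki–Hiyama–Kishi coupling (CrCl2, NiCl2 cat., chiral oxazoline–sulfonamide ligand, Et3N, THF, high dilution) would then form the same C13–C14 bond and return to the route at 29.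

2. Step 6 (bromonium cyclization). The tertiary alcohol may ionize without bromine participation, or the bromonium ion may be passed between alkenes; both erode stereochemical fidelity. The Lewis acid may also cleave the tert-butyl carbonate or ionize the allylic esters before ring closure, and proton loss from the C3 cation may compete with capture by the carbonate. The fallback moves the leaving group to the secondary carbon, where ionization is possible only with bromine participation and a milder Lewis acid suffices. It sets out from epoxide 5: opening at the tertiary carbon (MgBr2·OEt2, Et2O, −30 °C) would give the (6R,7S) tertiary bromide with a secondary alcohol F4, and acylation (2,3,5,6-tetrafluorobenzoyl chloride, pyridine, 4-(dimethylamino)pyridine cat.) its tetrafluorobenzoate F5. Ionization with Me2AlCl (CH2Cl2, −78 °C) would generate the same bromonium ion, which is again terminated by the carbonate, and return to the route at 7.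

3. Step 13 (ionic deoxygenation). Hydride may be delivered to the tertiary end of the allyl cation, or the cation may be captured by the neighbouring benzyloxy oxygen with loss of the benzyl group. The fallback makes the C1–aryl bond by allylic substitution instead of carbonyl addition and deoxygenation. It sets out from enal 11: Luche reduction (NaBH4, CeCl3·7H2O, MeOH, −40 °C) would give the allylic alcohol F6, and Appel bromination (CBr4, PPh3, CH2Cl2, 0 °C) the allylic bromide F7. Copper-catalysed SN2 coupling with arylmagnesium chloride 17 (CuI cat., THF, −40 °C; attack at the tertiary terminus is blocked by the quaternary product it would form) would return to the route at 19.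

Further compounds
F1 | step 21 | (E)-vinylstannane from 25 (SnBu3 on C13; not isolated) | CON(C)C(=O)C(C)(C)OC(=O)c1ccc(OCc2ccccc2)c(c1)CC1=C(C)CC[C@H](Br)[C@@]1(C)CC[C@@H](Br)[C@@](C)(O[Si](CC)(CC)CC)/C=C/[Sn](CCCC)(CCCC)CCCC
F2 | step 21 | (E)-vinyl iodide from F1 (I on C13) | CON(C)C(=O)C(C)(C)OC(=O)c1ccc(OCc2ccccc2)c(c1)CC1=C(C)CC[C@H](Br)[C@@]1(C)CC[C@@H](Br)[C@@](C)(O[Si](CC)(CC)CC)/C=C/I
F3 | step 21 | iodo aldehyde (2-methyl-1-oxopropan-2-yl ester of the acid of F2) | O=CC(C)(C)OC(=O)c1ccc(OCc2ccccc2)c(c1)CC1=C(C)CC[C@H](Br)[C@@]1(C)CC[C@@H](Br)[C@@](C)(O[Si](CC)(CC)CC)/C=C/I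
F4 | step 6 | tert-butyl (2E,10E)-(6R,7S)-7-bromo-6-hydroxy-3,7,11-trimethyl-12-(pivaloyloxy)dodeca-2,10-dien-1-yl carbonate | CC(C)(C)OC(=O)OC/C=C(\C)CC[C@@H](O)[C@@](C)(Br)CC/C=C(\C)COC(=O)C(C)(C)C
F5 | step 6 | 2,3,5,6-tetrafluorobenzoate of F4 (ester on the C6 oxygen) | CC(C)(C)OC(=O)OC/C=C(\C)CC[C@@H](OC(=O)c1c(F)c(F)cc(F)c1F)[C@@](C)(Br)CC/C=C(\C)COC(=O)C(C)(C)C
F6 | step 13 | [(5S,6S)-5-bromo-2,6-dimethyl-6-[(3E)-4-methyl-5-(pivaloyloxy)pent-3-en-1-yl]cyclohex-1-en-1-yl]methanol | OCC1=C(C)CC[C@H](Br)[C@@]1(C)CC/C=C(\C)COC(=O)C(C)(C)C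
F7 | step 13 | (2E)-5-[(1S,6S)-6-bromo-2-(bromomethyl)-1,3-dimethylcyclohex-2-en-1-yl]-2-methylpent-2-en-1-yl pivalate | BrCC1=C(C)CC[C@H](Br)[C@@]1(C)CC/C=C(\C)COC(=O)C(C)(C)C
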